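Amounts first: 0.10 M of G and 0.300 M of J stand against each other in each flask, and the flasks differ in how these go in.

| setting | cedar | alder | birch |
|---|---|---|---|
| G | 0.10 M | 0.10 M (fed, over 12 h) | 0.10 M |
| J | 0.300 M (fed, over 12 h) | 0.300 M | 0.300 M |
| time | 15 h | 15 h | 15 h |
| remark | all else is in the flask from the start; the feed brings no volume worth counting | all else is in the flask from the start; the feed brings no volume worth counting | everything together at the start |

    G → Q (k1 = 1.8 × 10⁻⁴ s⁻¹)
    G + J → G.J (k2 = 7.9 × 10⁻⁴ M⁻¹ s⁻¹)
    G.J → D (k3 = 6.7 × 10⁻⁴ s⁻¹)
    D ⇌ X (K4 = 0.34, k4 = 7.3 × 10⁻⁵ s⁻¹)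
    J + D ⇌ J.D (K5 = 0.36 M⁻¹, k5 = 0.0015 M⁻¹ s⁻¹)
    J + D ⇌ E (K6 = 4.2 M⁻¹, k6 = 4.2 × 10⁻⁴ M⁻¹ s⁻¹)

- the flask with the highest amount of Q, in percent of the G charged ("all alike" if they lie within 1.5 percentage points) (cedar / alder / birch / all alike)
- final Q, as a percentage of the G charged, in cedar
- final Q, as a percentage of the G charged, in alder
- final Q, as a percentage of the G charged, in birch

Q comes from G by one step, and G has one other way out, the step with J, so we ask which numbers reach that fork. At charged J the split number, the rate of G + J → G.J over the rate of G → Q, is 1.32. This is a selectivity factor, ten to the power 0.119, and the share of G reaching Q is one over one plus it, 43.2 %. Its constants must be known well: a factor of two up on 7.9 × 10⁻⁴ M⁻¹ s⁻¹ moves the logarithm by 0.301 and the share to 27.5 %, and the same on 1.8 × 10⁻⁴ s⁻¹ gives 60.3 %.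

The constants behind G.J feed neither G nor Q, so they reach Q through the J they take. A fall of J by 0.10 M lifts the share to 53.3 %, so rough values serve. In birch the time can be off widely, since 15 h is 22.5 lifetimes of G at charged J. But in alder G goes in until 12 h, so the last of it has 3.00 h to react, and the time has to be known better there.

The feed time matters for cedar. Over the lifetime of G on the step to Q, 1.54 h, the feed alone brings J to 0.0386 M, so the split number in cedar is 0.170, ten to the power −0.770, and the share 85.5 %. Alder starts with birch's J, so we give both 43.2 % as a low end, with falling J lifting it.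

The forecast names cedar and gives 87 % (83 % to 90 %) for cedar, 46 % (43 % to 50 %) for alder and 45 % (42 % to 48 %) for birch, its ground for cedar being: “Feeding J instead keeps J near zero”. Our figures lie lower, for cedar and for birch.

The flasks end with Q at 88.9 % in cedar, 46.5 % in alder and 46.0 % in birch, each inside the forecast's range, and cedar stands 43 percentage points above birch. In birch at 0.457 h, the half-life of G is 1.1 h by the step to Q against 0.90 h by the step with J, a split number read there of 1.19 and a share of 45.6 %. In a neighbour of birch charged with 1.2 M of J, the split number is 5.28 and the share 15.9 %, and that flask ends with Q at 16.5 %.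

The numbers of this flask were drawn at random within sensible limits; the flask was simulated.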